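Ring A, the fully substituted phloroglucinol ring, is disconnected at C4a–C5 and C8–C8a. Carbons C5 to C8, the oxygens on C5 and C7 and the C8 prenyl group come from one silyl vinylketene acetal. C4a and C8a are the alkene of an enantiopure 2-aryl-2,3-dihydro-4H-pyran-4-one that carries a phenylsulfinyl group on the carbon destined to be C4a. A single Diels–Alder reaction, followed in the same flask by loss of benzenesulfenic acid and methanol, closes and aromatises ring A with every substituent in place, while C2, set earlier by a catalytic asymmetric hetero-Diels–Alder reaction, is never touched.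

Key step: step 8

Assumption: the (S)-BINOL/Ti(OiPr)4 catalyst is taken to direct the diene to the Si face of the aryl aldehyde, as in the allylation with the same catalyst, which gives the (2S)-pyranone; should the first run show the opposite sense, (R)-BINOL is used and nothing else changes.

Ar = 3-(tert-butyldimethylsilyloxy)-4-methoxyphenyl in the names below.

Step 1
Reactants: 1 isovanillin (3-hydroxy-4-methoxybenzaldehyde)
Product: 2 3-(tert-butyldimethylsilyloxy)-4-methoxybenzaldehyde
Conditions: TBSCl, imidazole, DMF, rt
Reagents that add atoms: tert-butyldimethylsilyl chloride, CC(C)(C)[Si](C)(C)Cl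
Why: Routine silylation of a phenol, which masks the acidic OH that would otherwise quench the titanium catalyst and the silyl ketene acetal and would compete in the later methylation.

Step 2
Reactants: 2 3-(tert-butyldimethylsilyloxy)-4-methoxybenzaldehyde; 3 Danishefsky's diene ((E)-1-methoxy-3-(trimethylsilyloxy)buta-1,3-diene)
Product: 5 (2S)-2-Ar-2,3-dihydro-4H-pyran-4-one, via silyl aldol adduct 4 (not isolated)
Conditions: (S)-BINOL (20 mol%), Ti(OiPr)4 (10 mol%), 4 Å MS, Et2O, −20 °C; then CF3CO2H, CH2Cl2, 0 °C
Reagents that add atoms: none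
Why: Titanium–BINOL-catalysed hetero-Diels–Alder reaction of the Mukaiyama aldol/cyclisation type, in which the chiral Lewis acid should expose the Si face of the aldehyde to the diene terminus and so set C2 as S, after which trifluoroacetic acid closes the ring with loss of methanol and the trimethylsilyl group.

Step 3
Reactants: 5 (2S)-2-Ar-2,3-dihydro-4H-pyran-4-one
Product: 7 (2S)-2-Ar-5-(phenylthio)-2,3-dihydro-4H-pyran-4-one, via chloro sulfide adduct 6 (not isolated)
Conditions: PhSCl (distilled), CH2Cl2, −78 → 0 °C; then Et3N, 0 °C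
Reagents that add atoms: benzenesulfenyl chloride, ClSc1ccccc1
Why: Electrophilic sulfenylation of a vinylogous ester by addition–elimination, in which sulfur adds to the nucleophilic α-carbon C5, chloride caps the oxocarbenium ion at C6 and the amine removes HCl to restore the enone, as in the α-halogenation of dihydropyranones and the sulfenylation of glycals; C2 is not involved.

Step 4
Reactants: 7 (2S)-2-Ar-5-(phenylthio)-2,3-dihydro-4H-pyran-4-one
Product: 8 (2S)-2-Ar-5-(phenylsulfinyl)-2,3-dihydro-4H-pyran-4-one (both configurations at sulfur)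
Conditions: mCPBA (1.0 equiv), NaHCO3, CH2Cl2, −78 °C
Reagents that add atoms: 3-chloroperbenzoic acid, OOC(=O)c1cccc(Cl)c1
Why: Chemoselective sulfide-to-sulfoxide oxidation with one equivalent of peracid at low temperature, the enone alkene being electron-poor and the configuration at sulfur irrelevant because sulfur is expelled later.

Step 5
Reactants: 9 methyl acetoacetate; 10 prenyl bromide (1-bromo-3-methylbut-2-ene)
Product: 12 methyl 7-methyl-3-oxooct-6-enoate, via acetoacetate dianion 11 (not isolated)
Conditions: NaH, THF, 0 °C; n-BuLi, 0 °C; then 10, 0 °C → rt; aq. HCl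
Reagents that add atoms: none
Why: γ-Alkylation of the acetoacetate dianion (Weiler alkylation), whose more basic terminal carbanion should displace the primary allylic bromide by SN2.

Step 6
Reactants: 12 methyl 7-methyl-3-oxooct-6-enoate
Product: 14 methyl (2E)-3-methoxy-7-methylocta-2,6-dienoate, via dimethyl ketal 13 (not isolated)
Conditions: HC(OMe)3, H2SO4 (cat.), MeOH, rt; then distillation under reduced pressure
Reagents that add atoms: trimethyl orthoformate, COC(OC)OC
Why: Acid-catalysed ketalisation with the orthoformate as water scavenger, followed by loss of methanol on distillation, should give the conjugated β-methoxy enoate as the favoured E isomer, while catalytic acid in methanol at room temperature leaves the trisubstituted alkene alone.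

Step 7
Reactants: 14 methyl (2E)-3-methoxy-7-methylocta-2,6-dienoate
Product: 16 (3Z)-1,3-dimethoxy-7-methyl-1-(trimethylsilyloxy)octa-1,3,6-triene (mixture at C1=C2), via lithium dienolate 15 (not isolated)
Conditions: LiN(iPr)2 (LDA, commercial solution), THF, −78 °C; then TMSCl, −78 °C → rt; filtration under argon, bulb-to-bulb distillation
Reagents that add atoms: chlorotrimethylsilane, C[Si](C)(C)Cl
Why: γ-Deprotonation of the β-methoxy enoate and O-silylation of the extended dienolate is the standard preparation of Brassard-type dienes, and the cisoid transition state should place the side chain on the outside of the diene (3Z), the geometry that allows the s-cis conformer.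

Step 8
Reactants: 8 (2S)-2-Ar-5-(phenylsulfinyl)-2,3-dihydro-4H-pyran-4-one; 16 (3Z)-1,3-dimethoxy-7-methyl-1-(trimethylsilyloxy)octa-1,3,6-triene
Product: 20 (2S)-2-Ar-5-hydroxy-7-methoxy-8-(3-methylbut-2-en-1-yl)-2,3-dihydro-4H-chromen-4-one, via sulfinyl cycloadduct 17 (not isolated), via cyclohexadiene 18 (not isolated), via aryl trimethylsilyl ether 19 (not isolated)
Conditions: 16 (3 equiv), toluene, 25 → 90 °C; then 10% aq. citric acid, THF, rt
Reagents that add atoms: none
Why: Proposed new method: the electron-rich vinylketene acetal should add across the C5=C6 bond of the pyranone, whose LUMO is lowered by the ketone and the sulfinyl group on the same carbon, in an asynchronous concerted [4+2] cycloaddition (at the limit a Mukaiyama–Michael addition followed by collapse of the zwitterion), the closest known reaction type being the Diels–Alder reaction and aromatisation of 1,3-dioxygenated vinylketene acetals with halo- or sulfinyl-activated quinones and 3-sulfinylchromones. Ring A closes in the six-membered [4+2] mode through the bonds C8–C8a and C4a–C5. Regiochemistry, the one selectivity the step needs, follows from polarity: the nucleophilic diene terminus C4, which carries the prenyl chain, bonds to the enone β-carbon C6 (the future C8a), and the acetal carbon bonds to C5 (the future C4a), both acceptor groups sitting on C5. Because the addition is suprafacial the C8a hydrogen and the sulfinyl group are cis, so thermal syn-elimination of benzenesulfenic acid, easy for a sulfoxide α to a ketone, should give the C4a=C8a alkene, and 1,4-loss of methanol from C5 and C8, driven by aromatisation, leaves the C5 oxygen as a trimethylsilyl ether that the mild acidic work-up cleaves without touching the aryl tert-butyldimethylsilyl ether. No stereocentre survives, since the four transient sp3 centres are erased, so facial and endo/exo selectivity do not matter. C2 lies outside the reacting array and meets no base, and the excess of diene absorbs the sulfenic acid that is set free.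

Step 9
Reactants: 20 (2S)-2-Ar-5-hydroxy-7-methoxy-8-(3-methylbut-2-en-1-yl)-2,3-dihydro-4H-chromen-4-one
Product: 21 (2S)-2-Ar-5,7-dimethoxy-8-(3-methylbut-2-en-1-yl)-2,3-dihydro-4H-chromen-4-one
Conditions: MeI (excess), Ag2O, CH2Cl2, rt → 40 °C, dark
Reagents that add atoms: iodomethane, CI
Why: Silver-oxide-promoted O-methylation (Purdie conditions) alkylates hydrogen-bonded peri-hydroxy ketones without a soluble strong base, which should keep the flavanone from opening to the chalcone and so preserve C2.

Step 10
Reactants: 21 (2S)-2-Ar-5,7-dimethoxy-8-(3-methylbut-2-en-1-yl)-2,3-dihydro-4H-chromen-4-one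
Product: 22 (2S)-2-(3-hydroxy-4-methoxyphenyl)-5,7-dimethoxy-8-(3-methylbut-2-en-1-yl)-2,3-dihydro-4H-chromen-4-one (target)
Conditions: HF·pyridine, pyridine, THF, 0 °C → rt
Reagents that add atoms: none
Why: Fluoride cleavage of the aryl silyl ether under buffered, mildly acidic conditions should leave the ketone, the prenyl alkene, the methyl ethers and the base-sensitive C2 centre untouched.

Compound list
1 | isovanillin (3-hydroxy-4-methoxybenzaldehyde) | COc1ccc(C=O)cc1O | starting material
2 | 3-(tert-butyldimethylsilyloxy)-4-methoxybenzaldehyde | COc1ccc(C=O)cc1O[Si](C)(C)C(C)(C)C | intermediate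
3 | Danishefsky's diene, (E)-1-methoxy-3-(trimethylsilyloxy)buta-1,3-diene | CO/C=C/C(=C)O[Si](C)(C)C | starting material
4 | (1E,5S)-5-[3-(tert-butyldimethylsilyloxy)-4-methoxyphenyl]-1-methoxy-5-(trimethylsilyloxy)pent-1-en-3-one | COc1ccc([C@@H](O[Si](C)(C)C)CC(=O)/C=C/OC)cc1O[Si](C)(C)C(C)(C)C | intermediate
5 | (2S)-2-[3-(tert-butyldimethylsilyloxy)-4-methoxyphenyl]-2,3-dihydro-4H-pyran-4-one | COc1ccc([C@@H]2CC(=O)C=CO2)cc1O[Si](C)(C)C(C)(C)C | intermediate
6 | (6S)-6-[3-(tert-butyldimethylsilyloxy)-4-methoxyphenyl]-2-chloro-3-(phenylthio)tetrahydro-4H-pyran-4-one (mixture at the two new centres) | COc1ccc([C@@H]2CC(=O)C(Sc3ccccc3)C(Cl)O2)cc1O[Si](C)(C)C(C)(C)C | intermediate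
7 | (2S)-2-[3-(tert-butyldimethylsilyloxy)-4-methoxyphenyl]-5-(phenylthio)-2,3-dihydro-4H-pyran-4-one | COc1ccc([C@@H]2CC(=O)C(Sc3ccccc3)=CO2)cc1O[Si](C)(C)C(C)(C)C | intermediate
8 | (2S)-2-[3-(tert-butyldimethylsilyloxy)-4-methoxyphenyl]-5-(phenylsulfinyl)-2,3-dihydro-4H-pyran-4-one (both configurations at sulfur) | COc1ccc([C@@H]2CC(=O)C(S(=O)c3ccccc3)=CO2)cc1O[Si](C)(C)C(C)(C)C | intermediate
9 | methyl acetoacetate | COC(=O)CC(C)=O | starting material
10 | prenyl bromide (1-bromo-3-methylbut-2-ene) | CC(C)=CCBr | starting material
11 | sodium lithium dianion of methyl acetoacetate | COC([O-])=CC([O-])=C.[Na+].[Li+] | intermediate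
12 | methyl 7-methyl-3-oxooct-6-enoate | COC(=O)CC(=O)CCC=C(C)C | intermediate
13 | methyl 3,3-dimethoxy-7-methyloct-6-enoate | COC(=O)CC(OC)(OC)CCC=C(C)C | intermediate
14 | methyl (2E)-3-methoxy-7-methylocta-2,6-dienoate | CO/C(CCC=C(C)C)=C/C(=O)OC | intermediate
15 | lithium dienolate of 14 (lithium 1,3-dimethoxy-7-methylocta-1,3,6-trien-1-olate) | COC([O-])=C/C(OC)=C/CC=C(C)C.[Li+] | intermediate
16 | (3Z)-1,3-dimethoxy-7-methyl-1-(trimethylsilyloxy)octa-1,3,6-triene (mixture at C1=C2) | COC(O[Si](C)(C)C)=C/C(OC)=C/CC=C(C)C | intermediate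
17 | (2S)-2-[3-(tert-butyldimethylsilyloxy)-4-methoxyphenyl]-5,7-dimethoxy-8-(3-methylbut-2-en-1-yl)-4a-(phenylsulfinyl)-5-(trimethylsilyloxy)-2,3,4a,5,8,8a-hexahydro-4H-chromen-4-one (cis ring fusion, mixture at the transient centres) | COc1ccc([C@@H]2CC(=O)C3(S(=O)c4ccccc4)C(OC)(O[Si](C)(C)C)C=C(OC)C(CC=C(C)C)C3O2)cc1O[Si](C)(C)C(C)(C)C | intermediate
18 | (2S)-2-[3-(tert-butyldimethylsilyloxy)-4-methoxyphenyl]-5,7-dimethoxy-8-(3-methylbut-2-en-1-yl)-5-(trimethylsilyloxy)-2,3,5,8-tetrahydro-4H-chromen-4-one (mixture at C5 and C8) | COc1ccc([C@@H]2CC(=O)C3=C(O2)C(CC=C(C)C)C(OC)=CC3(OC)O[Si](C)(C)C)cc1O[Si](C)(C)C(C)(C)C | intermediate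
19 | (2S)-2-[3-(tert-butyldimethylsilyloxy)-4-methoxyphenyl]-7-methoxy-8-(3-methylbut-2-en-1-yl)-5-(trimethylsilyloxy)-2,3-dihydro-4H-chromen-4-one | COc1ccc([C@@H]2CC(=O)c3c(O[Si](C)(C)C)cc(OC)c(CC=C(C)C)c3O2)cc1O[Si](C)(C)C(C)(C)C | intermediate
20 | (2S)-2-[3-(tert-butyldimethylsilyloxy)-4-methoxyphenyl]-5-hydroxy-7-methoxy-8-(3-methylbut-2-en-1-yl)-2,3-dihydro-4H-chromen-4-one | COc1ccc([C@@H]2CC(=O)c3c(O)cc(OC)c(CC=C(C)C)c3O2)cc1O[Si](C)(C)C(C)(C)C | intermediate
21 | (2S)-2-[3-(tert-butyldimethylsilyloxy)-4-methoxyphenyl]-5,7-dimethoxy-8-(3-methylbut-2-en-1-yl)-2,3-dihydro-4H-chromen-4-one | COc1ccc([C@@H]2CC(=O)c3c(OC)cc(OC)c(CC=C(C)C)c3O2)cc1O[Si](C)(C)C(C)(C)C | intermediate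
22 | (2S)-2-(3-hydroxy-4-methoxyphenyl)-5,7-dimethoxy-8-(3-methylbut-2-en-1-yl)-2,3-dihydro-4H-chromen-4-one | COc1ccc([C@@H]2CC(=O)c3c(OC)cc(OC)c(CC=C(C)C)c3O2)cc1O | target

Total step count: 10. Longest linear sequence: 7 (steps 1, 2, 3, 4, 8, 9, 10); the diene branch (steps 5 to 7) joins at step 8.

Steps most likely to fail

Step 8 (proposed new method). The hindered bond between the acetal carbon and the sulfinyl-bearing carbon may not close, so that only a Michael-type adduct forms. The diene may also be consumed by silyl transfer to the liberated sulfenic acid before it has added, or elimination may outrun cycloaddition and destroy the dienophile. The fallback uses only established reaction types and brings ring A in ready-made. It sets out from prenyl bromide 10, together with commercial 5,7-dihydroxy-4H-chromen-4-one and commercial (3-hydroxy-4-methoxyphenyl)boronic acid, and comes back to the route at target 22. The non-chelated 7-OH of the dihydroxychromone is methylated (MeI, K2CO3, acetone) to 5-hydroxy-7-methoxy-4H-chromen-4-one F1. The chelated 5-OH is then alkylated with 10 (K2CO3, DMF, 60 °C) to 7-methoxy-5-(3-methylbut-2-en-1-yloxy)-4H-chromen-4-one F2. A Eu(fod)3-catalysed para-Claisen–Cope rearrangement (CHCl3, 60 °C), the established way from 5-prenyl ethers to 8-prenyl flavonoids, should give 5-hydroxy-7-methoxy-8-(3-methylbut-2-en-1-yl)-4H-chromen-4-one F3. Methylation (MeI, K2CO3, DMF), harmless here because no stereocentre is present, gives 5,7-dimethoxy-8-(3-methylbut-2-en-1-yl)-4H-chromen-4-one F4. Rhodium-catalysed asymmetric 1,4-addition of the arylboronic acid ([Rh(OH)(cod)]2, the antipode of an electron-poor MeO-BIPHEP-type diphosphine that gives the 2S product, toluene/water), a known flavanone synthesis, then sets C2 and delivers 22.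

Step 3. The sulfenyl chloride may add without clean dehydrochlorination, may attack the electron-rich arene, or the acid released may erode the silyl ether. The fallback separates halogenation from C–S bond formation; it sets out from 5 and comes back at 7. α-Iodination of the enone (I2, pyridine, CH2Cl2, rt) gives (2S)-2-[3-(tert-butyldimethylsilyloxy)-4-methoxyphenyl]-5-iodo-2,3-dihydro-4H-pyran-4-one F5. Palladium-catalysed C–S coupling with thiophenol (Pd2(dba)3, Xantphos, i-Pr2NEt, dioxane, 80 °C) then gives 7.

Step 9. Alkylation of the hydrogen-bonded phenol may be slow, and prolonged exposure to the basic silver oxide may open the flavanone to the chalcone, with loss of configuration at C2 on reclosure. The fallback replaces base-mediated alkylation by redox condensation; it sets out from 20 and comes back at 21. Mitsunobu methylation (MeOH, PPh3, DIAD, THF, 0 °C → rt) activates methanol as an alkoxyphosphonium ion and uses the chelated phenol as the acidic partner, a mode of alkylation known for the 5-OH of flavanones, so that no metal base is present; no compound outside the route is made (F0).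

Further compounds
F1 | step 8 | 5-hydroxy-7-methoxy-4H-chromen-4-one | COc1cc(O)c2c(c1)occc2=O
F2 | step 8 | 7-methoxy-5-(3-methylbut-2-en-1-yloxy)-4H-chromen-4-one | COc1cc(OCC=C(C)C)c2c(c1)occc2=O
F3 | step 8 | 5-hydroxy-7-methoxy-8-(3-methylbut-2-en-1-yl)-4H-chromen-4-one | COc1cc(O)c2c(c1CC=C(C)C)occc2=O
F4 | step 8 | 5,7-dimethoxy-8-(3-methylbut-2-en-1-yl)-4H-chromen-4-one | COc1cc(OC)c2c(c1CC=C(C)C)occc2=O
F5 | step 3 | (2S)-2-[3-(tert-butyldimethylsilyloxy)-4-methoxyphenyl]-5-iodo-2,3-dihydro-4H-pyran-4-one | COc1ccc([C@@H]2CC(=O)C(I)=CO2)cc1O[Si](C)(C)C(C)(C)C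
F0 | step 9 | none | none
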